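## Analysis of the target

Target 16 is a flavone, a 2-aryl-4H-chromen-4-one. Benzo ring A (C4a, C5 to C8, C8a) is fused to pyranone ring C (O1, C2, C3, C4), and aryl ring B sits on C2. There is no stereocenter. The C2–C1' bond is twisted by the C3 and C2' methoxyls but is not a stable axis, so nothing stereochemical has to be set or preserved. The real problem is six oxygen substituents, two of which must end as free phenols. Ring A carries oxygen on C5, C7 and C8, ring C a methoxyl on C3, and ring B a methoxyl on C2' and a hydroxyl on C5'. The C5 hydroxyl is hydrogen-bonded to the C4 carbonyl, whereas the C5' hydroxyl is an ordinary phenol. The sensitive points are: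

- the pyranone, which hydroxide can open by addition at C2;
- the electron-rich ring A, which is easily oxidised;
- the C3 methoxyl, which flanks the same carbonyl as the C5 oxygen and can be lost with it;
- the 5,7,8-pattern itself, which can slip to the 5,6,7-pattern if ring C opens while both ortho oxygens of ring A are free.

The strategy rests on one feature. Cutting ring C at O1–C2 and C4–C4a leaves ring A as phenol 6, whose C6 is the only unsubstituted carbon ortho to the hydroxyl. The same cut leaves C2, C3, C4 and ring B as the α-methoxy β-ketoester 11, which already carries the C3 methoxyl.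

## Retrosynthetic reasoning

**16 from 15 (O–S bond at C5').** The last operation should touch only a protecting group. The C5' oxygen is carried as a methanesulfonate because this group is not nucleophilic, has no benzylic or acid-labile bond, and should pass through a high-temperature melt unchanged. Its removal needs base, which is the one reagent the pyranone dislikes. The cleavage is therefore placed after the C5 phenol is free: in 15 the base first makes the C5 phenoxide, which feeds electron density into the C4 carbonyl and makes C2 a poorer acceptor.

**15 from 14 (O–CH3 bond at C5).** All four ring A and ring C oxygens are carried as methyl ethers, and the C5 ether is distinguished only at the end by its position. It is the one ether that can form a six-membered chelate with the C4 carbonyl around a Lewis acid. The forward reaction must cleave this one O–CH3 bond and leave the C3, C7, C8 and C2' ethers and the sulfonate alone.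

**14 from 6 and 11 (C4–C4a and O1–C2; ring C).** This is the central cut. It divides the molecule into two halves of similar size, and each half already has every oxygen in its final place. A cut at C2–C1' or C2–C3 would instead leave a chromone that still has to be functionalised. In the forward direction the ester carbon of 11 must bond to C6 of phenol 6 and the phenol oxygen must bond to the ring B ketone carbon, in that sense and not the reverse (the reverse gives a 4-arylcoumarin). The reaction passes through acylketene 12 and the ortho-hydroxyaryl diketone 13. No protecting group is needed on the phenol of 6, because that oxygen becomes O1.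

**11 from 9 and 10, and 9 from 8 and 7 (C2–C3 bond, flavone numbering).** The ketoester is cut between the aroyl carbon and the α-carbon. This gives acid chloride 9 and ester 10, which supplies C3 with its methoxyl and C4. The forward reaction is a crossed ester-enolate acylation. It has to be fast and cold so that the enolate does not touch the acidic methyl group of the sulfonate. Acid chloride 9 goes back through acid 8 to the hydroxy acid 7, sulfonylated on the phenol.

**6 from 5, 4, 3, 2 and 1 (C–O bond at the future C8).** Phenol 6 has four oxygens in a 1,2,3,5 arrangement with the free hydroxyl at the end of the contiguous three. Aldehyde 1 has three of them, and its formyl carbon sits where the fourth is needed. An aryl migration to oxygen (2 to formate 3 to phenol 4) installs that oxygen. The original hydroxyl of 1 is held as a benzyl ether in 2, 4 and 5, so that the new oxygen is methylated and the old one is released, giving 6 and not its isomer.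

## Alternatives that were turned down

Alternative 1: This route cuts C4a–C4 and C4–C3 and takes C4 from the carbonylation atmosphere. Aryl iodide A2 (ring A, phenol oxygen as methoxymethyl ether) and the enolate of ring B ketone A3 are joined carbonylatively under Pd(dba)2 (zerovalent palladium) with a diphosphine. The product is the open 1,3-diketone A1; no ring closes.
- For it: the C–I bond fixes where ring A reacts, the temperature is moderate, and the coupling is convergent.
- Against it: the iodine of A2 lies between two alkoxy groups on a very electron-rich ring, which is a poor case for oxidative addition and for acyl transfer from palladium. The nucleophile is an α-methoxy ketone enolate reacting at a secondary carbon. Direct α-arylation without carbonyl insertion competes whenever insertion is slow. The product A1 is a more acidic 2-substituted dione that can bind the metal or be O-acylated.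
- A2 must itself be made from phenol 6 by protection and a regioselective iodination, so the ring A site question is only moved earlier. After the coupling, the acetal must be removed and the ring closed with acid, and the benzyl and C5 methyl groups must still come off.
- Comparison: it is stronger on regiochemical certainty at ring A and on mildness. The chosen route offers ring closure in the same operation, no metal, no halide, no phenol protection, and at least three fewer operations.

Alternative 2: This route builds ring A last, cutting C4a–C5. Heating the hydroxycyclobutenone A5 (racemic at the carbinol carbon) should open it to a dienylketene. That ketene closes by 6π electrocyclisation onto the pyranone C=C and tautomerises to the 5,8-quinol A4.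
- For it: the ring A pattern is written into the four-membered ring, so C7 methoxyl and the 5,8-oxygens arise without regiochemical doubt. The C5 hydroxyl is born free and chelated, so no late demethylation is needed, and the C8 hydroxyl can be methylated beside it. On these points it is stronger than the chosen route.
- Against it: A5 needs a fully substituted γ-pyranone, already holding ring B and the C3 methoxyl, to act as a carbon nucleophile at the future C8a. A metallated 4-pyranone is itself an enone acceptor. It must also add to the correct carbonyl of an unsymmetrical methoxycyclobutenedione. The pyranone must first be made by other annulation chemistry, so the rearrangement is extra work on top of a chromone-type synthesis. A4 is an electron-rich para-hydroquinone, easily oxidised in air to the quinone, and it still needs selective methylation and debenzylation.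
- Comparison: the chosen route takes ring A with all four oxygens in place in four routine steps from aldehyde 1 and is much shorter.

Alternative 3: This route cuts O1–C2 and replaces the C3 methoxyl by iodine. An electrophilic iodine reagent activates the triple bond of alkynone A7. The ring A methoxy oxygen ortho to the ketone adds to the alkyne carbon bearing ring B (6-endo-dig), the methyl group leaves as its halide, and the 3-iodochromone A6 results.
- For it: the conditions are cold and mild. The ring A site is fixed by the ketone, so no para-acylation question arises; on this point it is stronger. Both phenols are masked alike and freed together.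
- Against it: ring B has its own methoxyl ortho to the alkyne. Its oxygen can attack the other alkyne carbon (5-endo-dig), the known route from 2-alkynylanisoles to 3-iodobenzofurans. This competition is built into the 2'-methoxy pattern of this target. The C3 iodide must then be exchanged for methoxyl, for instance by a CuI-mediated coupling with methoxide on a hindered, base-sensitive chromone. Ring A must be supplied as a pentasubstituted benzoyl unit, which is harder to reach than phenol 6.
- Comparison: the chosen route brings the C3 methoxyl in with ester 10 and needs no functionalisation after ring closure.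

Key step: step 8

Remark on the chemistry: compounds 1, 7 and 10 are taken to be purchasable, and the two closing deprotections are run Lewis acid first, base second.

## Route

Step 1
Reactants: 1 2-hydroxy-4,6-dimethoxybenzaldehyde
Product: 2 2-(benzyloxy)-4,6-dimethoxybenzaldehyde
Conditions: BnBr, K2CO3, DMF, 60 °C
Reagents that add atoms: benzyl bromide, BrCc1ccccc1
Why: Williamson ether synthesis; the hydrogen-bonded ortho-hydroxyl is deprotonated by carbonate in DMF and alkylated by the benzylic bromide, masking the oxygen that must later be the free phenol of ring A.

Step 2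
Reactants: 2 2-(benzyloxy)-4,6-dimethoxybenzaldehyde
Product: 4 2-(benzyloxy)-4,6-dimethoxyphenol, via aryl formate 3 (not isolated)
Conditions: mCPBA, CH2Cl2, 0 °C to rt; aq. Na2SO3; then K2CO3 (cat.), MeOH, rt
Reagents that add atoms: 3-chloroperoxybenzoic acid (mCPBA), O=C(OO)c1cccc(Cl)c1
Why: Baeyer–Villiger (Dakin-type) oxidation; in the peracid adduct the aryl group, activated by alkoxy groups ortho and para, migrates in preference to hydride and gives formate 3, and the peracid is destroyed before methanolysis so that the oxidisable phenol 4 never meets oxidant.

Step 3
Reactants: 4 2-(benzyloxy)-4,6-dimethoxyphenol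
Product: 5 1-(benzyloxy)-2,3,5-trimethoxybenzene
Conditions: MeI, K2CO3, acetone, reflux
Reagents that add atoms: iodomethane, CI
Why: O-methylation of a phenoxide (Williamson); the flanked hydroxyl is still readily alkylated by the small electrophile, and this fixes the future C8 methoxyl.

Step 4
Reactants: 5 1-(benzyloxy)-2,3,5-trimethoxybenzene
Product: 6 2,3,5-trimethoxyphenol
Conditions: H2 (1 atm), Pd/C, EtOAc–MeOH, rt
Reagents that add atoms: none
Why: Hydrogenolysis of the benzylic C–O bond; the methyl ethers and the arene are inert under these conditions, and the air-sensitive phenol is used promptly under argon.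

Step 5
Reactants: 7 5-hydroxy-2-methoxybenzoic acid
Product: 8 2-methoxy-5-(methanesulfonyloxy)benzoic acid
Conditions: MsCl (excess, slow addition), aq. NaOH (pH 10–11), THF–H2O, 0–5 °C; then HCl to pH 1
Reagents that add atoms: methanesulfonyl chloride, CS(=O)(=O)Cl
Why: Schotten–Baumann sulfonylation of the phenoxide; any acyl sulfonate formed at the carboxylate is hydrolysed again in the aqueous base, so the free acid is recovered on acidification.

Step 6
Reactants: 8 2-methoxy-5-(methanesulfonyloxy)benzoic acid
Product: 9 2-methoxy-5-(methanesulfonyloxy)benzoyl chloride
Conditions: (COCl)2, DMF (cat.), CH2Cl2, 0 °C to rt; concentrate, use crude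
Reagents that add atoms: oxalyl chloride, O=C(Cl)C(=O)Cl
Why: Acid chloride formation through the Vilsmeier-type chloroiminium catalyst; the aryl sulfonate and the methyl ether are inert to it.

Step 7
Reactants: 9 2-methoxy-5-(methanesulfonyloxy)benzoyl chloride; 10 ethyl methoxyacetate
Product: 11 ethyl 2-methoxy-3-[2-methoxy-5-(methanesulfonyloxy)phenyl]-3-oxopropanoate
Conditions: 10 (2.1 equiv), LiN(SiMe3)2 (2.0 equiv), THF, −78 °C; then 9, −78 °C; AcOH quench at −78 °C
Reagents that add atoms: none
Why: Crossed Claisen condensation (C-acylation of a preformed lithium ester enolate by an acid chloride); the second enolate equivalent takes the acidic proton of the product, and full preformation of the enolate, exact stoichiometry and a cold quench keep free amide base and excess enolate away from the sulfonate methyl group.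

Step 8
Reactants: 6 2,3,5-trimethoxyphenol; 11 ethyl 2-methoxy-3-[2-methoxy-5-(methanesulfonyloxy)phenyl]-3-oxopropanoate
Product: 14 3,5,7,8-tetramethoxy-2-[2-methoxy-5-(methanesulfonyloxy)phenyl]-4H-chromen-4-one, via aroyl(methoxy)ketene 12 (not isolated), via hydroxyaryl diketone 13 (not isolated)
Conditions: neat melt, 11 (1.5 equiv), 240–250 °C, slow Ar stream, 2–3 h, EtOH and H2O distilled out (Ph2O as diluent if needed)
Reagents that add atoms: none
Why: Mentzer thermal chromone synthesis, the uncatalysed relative of the Simonis condensation. The enol form of 11 should lose ethanol on heating to give acylketene 12; attack of 12 on the phenol oxygen only gives an aryl ester that reverts to 12 at this temperature, so that pathway is not a loss. Carbon attack at C6 of 6, the only free position ortho to the hydroxyl, forms C4–C4a and gives diketone 13; the hydroxyl can pass its proton to the ketene oxygen in a six-membered array, which favours ortho attack. The phenolic oxygen of 13 then adds to the ring B ketone carbon in a 6-exo-trig closure, and loss of water forms O1–C2 and the aromatic pyranone, which makes the sequence irreversible. The chromone sense (ester carbon to ring, ketone carbon to oxygen) is favoured over the Pechmann coumarin sense because no strong protic acid is present to activate the ketone toward the arene, and the α-methoxyl disfavours the coumarin pathway further. The competing site C4 of 6, para to the hydroxyl, is flanked by two methoxyls and lacks the proton relay. The sulfonate is inert in the melt, and no stereocenter is formed.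

Step 9
Reactants: 14 3,5,7,8-tetramethoxy-2-[2-methoxy-5-(methanesulfonyloxy)phenyl]-4H-chromen-4-one
Product: 15 5-hydroxy-3,7,8-trimethoxy-2-[2-methoxy-5-(methanesulfonyloxy)phenyl]-4H-chromen-4-one
Conditions: BCl3 (1 M in CH2Cl2, 2–3 equiv), CH2Cl2, −78 to 0 °C; then aq. HCl–MeOH
Reagents that add atoms: none
Why: Chelation-controlled Lewis-acid ether cleavage; boron bridges the C4 carbonyl and the peri C5 oxygen in a six-membered chelate and chloride removes that methyl group, whereas the C3 methoxyl could only form a more strained five-membered chelate, and the other ethers and the sulfonate are not activated at 0 °C.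

Step 10
Reactants: 15 5-hydroxy-3,7,8-trimethoxy-2-[2-methoxy-5-(methanesulfonyloxy)phenyl]-4H-chromen-4-one
Product: 16 5,5'-dihydroxy-3,7,8,2'-tetramethoxyflavone [5-hydroxy-2-(5-hydroxy-2-methoxyphenyl)-3,7,8-trimethoxy-4H-chromen-4-one]
Conditions: KOH, MeOH–H2O, 50 °C, Ar; then dil. HCl
Reagents that add atoms: none
Why: Alkaline cleavage of an aryl methanesulfonate (attack at sulfur or E1cB loss through the sulfonyl carbanion); the C5 phenoxide forms first and donates into the pyranone, lowering the electrophilicity of C2, so ring C should survive while the sulfonate is removed, and acidification releases the diphenol.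

## Compound list

1 | 2-hydroxy-4,6-dimethoxybenzaldehyde | COc1cc(O)c(C=O)c(OC)c1 | starting material
2 | 2-(benzyloxy)-4,6-dimethoxybenzaldehyde | COc1cc(OCc2ccccc2)c(C=O)c(OC)c1 | intermediate
3 | 2-(benzyloxy)-4,6-dimethoxyphenyl formate | COc1cc(OCc2ccccc2)c(OC=O)c(OC)c1 | intermediate (not isolated)
4 | 2-(benzyloxy)-4,6-dimethoxyphenol | COc1cc(OCc2ccccc2)c(O)c(OC)c1 | intermediate
5 | 1-(benzyloxy)-2,3,5-trimethoxybenzene | COc1cc(OCc2ccccc2)c(OC)c(OC)c1 | intermediate
6 | 2,3,5-trimethoxyphenol | COc1cc(O)c(OC)c(OC)c1 | intermediate
7 | 5-hydroxy-2-methoxybenzoic acid | COc1ccc(O)cc1C(=O)O | starting material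
8 | 2-methoxy-5-(methanesulfonyloxy)benzoic acid | COc1ccc(OS(C)(=O)=O)cc1C(=O)O | intermediate
9 | 2-methoxy-5-(methanesulfonyloxy)benzoyl chloride | COc1ccc(OS(C)(=O)=O)cc1C(=O)Cl | intermediate
10 | ethyl methoxyacetate | CCOC(=O)COC | starting material
11 | ethyl 2-methoxy-3-[2-methoxy-5-(methanesulfonyloxy)phenyl]-3-oxopropanoate | CCOC(=O)C(OC)C(=O)c1cc(OS(C)(=O)=O)ccc1OC | intermediate
12 | [2-methoxy-5-(methanesulfonyloxy)benzoyl](methoxy)ketene, 2-methoxy-3-[2-methoxy-5-(methanesulfonyloxy)phenyl]-3-oxoprop-1-en-1-one | COC(=C=O)C(=O)c1cc(OS(C)(=O)=O)ccc1OC | intermediate (not isolated)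
13 | 1-(2-hydroxy-3,4,6-trimethoxyphenyl)-2-methoxy-3-[2-methoxy-5-(methanesulfonyloxy)phenyl]propane-1,3-dione | COc1cc(OC)c(C(=O)C(OC)C(=O)c2cc(OS(C)(=O)=O)ccc2OC)c(O)c1OC | intermediate (not isolated)
14 | 3,5,7,8-tetramethoxy-2-[2-methoxy-5-(methanesulfonyloxy)phenyl]-4H-chromen-4-one | COc1ccc(OS(C)(=O)=O)cc1-c1oc2c(OC)c(OC)cc(OC)c2c(=O)c1OC | intermediate
15 | 5-hydroxy-3,7,8-trimethoxy-2-[2-methoxy-5-(methanesulfonyloxy)phenyl]-4H-chromen-4-one | COc1ccc(OS(C)(=O)=O)cc1-c1oc2c(OC)c(OC)cc(O)c2c(=O)c1OC | intermediate
16 | 5,5'-dihydroxy-3,7,8,2'-tetramethoxyflavone | COc1ccc(O)cc1-c1oc2c(OC)c(OC)cc(O)c2c(=O)c1OC | target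

## Step count and risk

Total step count: 10. Longest linear sequence: 7 steps (steps 1, 2, 3, 4, 8, 9, 10 from aldehyde 1); the ring B branch (steps 5, 6, 7) joins at step 8.

Steps least certain to work:

**Step 8 (key step).** Three things are most likely to go wrong. Ketene 12 may dimerise instead of being captured. Carbon acylation may occur at C4 of the phenol, para to the hydroxyl, where no ring can close. The electron-rich phenol may slowly decompose in the melt. The excess of 11 and the argon stream address the first and third; the second depends on the ortho preference argued above.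

Fallback: the two bonds of ring C are formed in separate, directed operations, setting out from 6 and 9 and coming back at 13.
- Acylation of 6 with methoxyacetic acid in BF3·OEt2 at 80–90 °C (Friedel–Crafts/Fries manifold) should give 1-(2-hydroxy-3,4,6-trimethoxyphenyl)-2-methoxyethan-1-one F1. Here the ortho ketone is the thermodynamic product, held as its difluoroboron chelate.
- Esterification of F1 with acid chloride 9 (pyridine, DMAP) gives 2-(methoxyacetyl)-3,5,6-trimethoxyphenyl 2-methoxy-5-(methanesulfonyloxy)benzoate F2.
- Baker–Venkataraman rearrangement of F2 (KOH, pyridine, 50 °C) transfers the aroyl group to the α-carbon and returns to the route at diketone 13.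
- H2SO4 (cat.) in AcOH closes 13 to 14.

**Step 7.** The risk is proton abstraction from the sulfonate methyl group by the enolate or by residual amide base. That would cause loss or self-condensation of the protecting group. Over-acylation of the product enolate is a second risk.

Fallback: a route without strong base, from 8 to 11.
- Acid 8 is activated with 1,1'-carbonyldiimidazole and treated with potassium ethyl malonate, MgCl2 and Et3N. Decarboxylation on acid work-up gives ethyl 3-[2-methoxy-5-(methanesulfonyloxy)phenyl]-3-oxopropanoate F3.
- Diazo transfer with 4-acetamidobenzenesulfonyl azide and Et3N gives ethyl 2-diazo-3-[2-methoxy-5-(methanesulfonyloxy)phenyl]-3-oxopropanoate F4.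
- Rh2(OAc)4-catalysed O–H insertion of the derived carbenoid into methanol gives 11.

**Step 9.** The risk is poor site selectivity of the ether cleavage. The C3 methyl ether, the other oxygen beside the carbonyl, may be lost together with the C5 methyl ether.

Fallback: selectivity is moved from the cleavage to a re-alkylation, from 14 to 15.
- Both carbonyl-flanking ethers are cleaved on purpose (BBr3, 2.2 equiv, CH2Cl2, −78 to 0 °C) to give 3,5-dihydroxy-7,8-dimethoxy-2-[2-methoxy-5-(methanesulfonyloxy)phenyl]-4H-chromen-4-one F5.
- One equivalent of Me2SO4 with K2CO3 in acetone then methylates the C3 hydroxyl. The strongly chelated C5 hydroxyl is the least reactive phenol of a flavonol, so this should return 15.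

**Step 10.** The risk is addition of hydroxide to C2 before the sulfonate has gone. That would open ring C and lead to retro-Claisen fragmentation, or to reclosure through the C5 oxygen to the 5,6,7-isomer.

Fallback: the base step is removed by changing the C5' protecting group, setting out from 7 and 10 and coming back at 16.
- Acid 7 with BnBr and K2CO3 gives benzyl 5-(benzyloxy)-2-methoxybenzoate F6.
- LiOH in THF–H2O gives 5-(benzyloxy)-2-methoxybenzoic acid F7.
- (COCl)2 gives 5-(benzyloxy)-2-methoxybenzoyl chloride F8.
- Acylation of the lithium enolate of 10, as in step 7, gives ethyl 3-[5-(benzyloxy)-2-methoxyphenyl]-2-methoxy-3-oxopropanoate F9.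
- The melt with 6, as in step 8, gives 2-[5-(benzyloxy)-2-methoxyphenyl]-3,5,7,8-tetramethoxy-4H-chromen-4-one F10.
- BCl3 with pentamethylbenzene (CH2Cl2, −78 to 0 °C) removes the benzyl group and the chelated C5 methyl group in one flask to give 16.

## Further compounds

F1 | step 8 | 1-(2-hydroxy-3,4,6-trimethoxyphenyl)-2-methoxyethan-1-one | COCC(=O)c1c(OC)cc(OC)c(OC)c1O
F2 | step 8 | 2-(methoxyacetyl)-3,5,6-trimethoxyphenyl 2-methoxy-5-(methanesulfonyloxy)benzoate | COCC(=O)c1c(OC)cc(OC)c(OC)c1OC(=O)c1cc(OS(C)(=O)=O)ccc1OC
F3 | step 7 | ethyl 3-[2-methoxy-5-(methanesulfonyloxy)phenyl]-3-oxopropanoate | CCOC(=O)CC(=O)c1cc(OS(C)(=O)=O)ccc1OC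
F4 | step 7 | ethyl 2-diazo-3-[2-methoxy-5-(methanesulfonyloxy)phenyl]-3-oxopropanoate | CCOC(=O)C(=[N+]=[N-])C(=O)c1cc(OS(C)(=O)=O)ccc1OC
F5 | step 9 | 3,5-dihydroxy-7,8-dimethoxy-2-[2-methoxy-5-(methanesulfonyloxy)phenyl]-4H-chromen-4-one | COc1ccc(OS(C)(=O)=O)cc1-c1oc2c(OC)c(OC)cc(O)c2c(=O)c1O
F6 | step 10 | benzyl 5-(benzyloxy)-2-methoxybenzoate | COc1ccc(OCc2ccccc2)cc1C(=O)OCc1ccccc1
F7 | step 10 | 5-(benzyloxy)-2-methoxybenzoic acid | COc1ccc(OCc2ccccc2)cc1C(=O)O
F8 | step 10 | 5-(benzyloxy)-2-methoxybenzoyl chloride | COc1ccc(OCc2ccccc2)cc1C(=O)Cl
F9 | step 10 | ethyl 3-[5-(benzyloxy)-2-methoxyphenyl]-2-methoxy-3-oxopropanoate | CCOC(=O)C(OC)C(=O)c1cc(OCc2ccccc2)ccc1OC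
F10 | step 10 | 2-[5-(benzyloxy)-2-methoxyphenyl]-3,5,7,8-tetramethoxy-4H-chromen-4-one | COc1ccc(OCc2ccccc2)cc1-c1oc2c(OC)c(OC)cc(OC)c2c(=O)c1OC
A1 | alternative 1 | 1-[5-(benzyloxy)-2-methoxyphenyl]-2-methoxy-3-[2-(methoxymethoxy)-3,4,6-trimethoxyphenyl]propane-1,3-dione | COCOc1c(C(=O)C(OC)C(=O)c2cc(OCc3ccccc3)ccc2OC)c(OC)cc(OC)c1OC
A2 | alternative 1 | 1-iodo-3,4,6-trimethoxy-2-(methoxymethoxy)benzene | COCOc1c(I)c(OC)cc(OC)c1OC
A3 | alternative 1 | 1-[5-(benzyloxy)-2-methoxyphenyl]-2-methoxyethan-1-one | COCC(=O)c1cc(OCc2ccccc2)ccc1OC
A4 | alternative 2 | 2-[5-(benzyloxy)-2-methoxyphenyl]-5,8-dihydroxy-3,7-dimethoxy-4H-chromen-4-one | COc1ccc(OCc2ccccc2)cc1-c1oc2c(O)c(OC)cc(O)c2c(=O)c1OC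
A5 | alternative 2 | 4-{6-[5-(benzyloxy)-2-methoxyphenyl]-5-methoxy-4-oxo-4H-pyran-2-yl}-4-hydroxy-3-methoxycyclobut-2-en-1-one (racemic) | O=C1C=C(OC)C1(O)c1cc(=O)c(OC)c(-c2cc(OCc3ccccc3)ccc2OC)o1
A6 | alternative 3 | 3-iodo-7,8-dimethoxy-2-[2-methoxy-5-(tosyloxy)phenyl]-4-oxo-4H-chromen-5-yl 4-methylbenzenesulfonate | COc1ccc(OS(=O)(=O)c2ccc(C)cc2)cc1-c1oc2c(OC)c(OC)cc(OS(=O)(=O)c3ccc(C)cc3)c2c(=O)c1I
A7 | alternative 3 | 3,4,5-trimethoxy-2-{3-[2-methoxy-5-(tosyloxy)phenyl]prop-2-ynoyl}phenyl 4-methylbenzenesulfonate | COc1ccc(OS(=O)(=O)c2ccc(C)cc2)cc1C#CC(=O)c1c(OC)c(OC)c(OC)cc1OS(=O)(=O)c1ccc(C)cc1
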